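A direct plan would convert one carboxyl of dodecanedioic acid A1 into the benzyl ester, 12-(benzyloxy)-12-oxododecanoic acid A2, and would join A2 with palmitic acid A3 by mixed Kolbe electrolysis, forming the C11–C12 bond from two anodic primary radicals. Its weakest steps would be two. The half-esterification would be only statistical and would leave A1 and dibenzyl dodecanedioate A4 to be removed. The anodic cross-coupling would be statistical as well, so that the target would have to be parted from triacontane A5 and dibenzyl docosanedioate A6, all waxy neutral solids, and the benzyl ester would have to survive alkoxide formed at the cathode.

The route rests on the C1–C2 bond and the ester C1–O bond. The unbranched, unfunctionalised chain C2–C26 is brought in as a linear C25 olefin, and the carboxyl carbon as carbon monoxide. In the key step a palladium hydride walks the double bond of pentacos-12-ene along the chain, and only the terminal, linear acyl is trapped by benzyl alcohol: olefin, CO and alcohol give the target in one operation without by-product. As both chain ends are equivalent, every positional and geometrical olefin isomer converges on the same ester. Statistical half-esterification and statistical radical pairing have no counterpart, and the benzyl ester never meets an alkoxide.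

Key step: step 2

Step 1
Reactants: 1 dodecyltriphenylphosphonium bromide; 2 tridecanal
Product: 4 (Z)-pentacos-12-ene, via dodecylidenetriphenylphosphorane 3 (not isolated)
Conditions: 1 (1.1 equiv), NaN(SiMe3)2 (1.05 equiv), THF, 0 °C; then 2 (1.0 equiv), −78 °C to rt; hexane trituration, filtration through SiO2 (hexane)
Reagents that add atoms: none
Why: Wittig olefination, in which the non-stabilised ylide 3, generated free of lithium salts, adds to aldehyde 2 and the oxaphosphetane collapses to the olefin and triphenylphosphine oxide; kinetic control should favour the Z isomer, but the geometry is without consequence because step 2 erases it, and the pure hydrocarbon is freed from the phosphine oxide by filtration through silica in hexane.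

Step 2
Reactants: 4 (Z)-pentacos-12-ene; 5 carbon monoxide; 6 benzyl alcohol
Product: 7 benzyl hexacosanoate
Conditions: Pd(OAc)2 (1 mol%), 1,2-bis(di-tert-butylphosphinomethyl)benzene (4 mol%), MeSO3H (8 mol%), 6 (5 equiv), toluene, 5 (30 bar), 90 °C; SiO2 (hexane/EtOAc), recrystallisation from acetone
Reagents that add atoms: none
Why: The palladium hydride formed from Pd(OAc)2, the diphosphine and the acid adds to the C12=C13 bond of 4 and, by repeated β-hydride elimination and re-insertion, moves the metal along the chain over some twelve positions, so that all secondary alkyls and the primary pentacosyl-palladium are in fast equilibrium; CO inserts, and benzyl alcohol cleaves the unhindered linear acyl far faster than any branched acyl held between the four tert-butyl groups, which forms the C1–C2 and C1–O bonds and returns the hydride. The closest known reaction type is the isomerising alkoxycarbonylation of long-chain internal olefins (internal octenes, methyl oleate) to linear terminal esters with this catalyst, and benzyl alcohol is an established nucleophile in palladium-catalysed alkoxycarbonylation of olefins. No ring closes and no stereocentre is created, and the Z/E geometry of 4 is erased. The step needs terminal against internal carbonylation, which the bulk of the ligand should secure under Curtin–Hammett control, and it needs no choice of direction, because C1 and C25 of 4 are equivalent methyl termini and the chain carries no group that could hold the migrating hydride. Three components are joined with complete atom economy, and no hydrogen is present that could cleave the benzyl ester.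

**Compound list**
1 | dodecyltriphenylphosphonium bromide | CCCCCCCCCCCC[P+](c1ccccc1)(c1ccccc1)c1ccccc1.[Br-] | starting material
2 | tridecanal | CCCCCCCCCCCCC=O | starting material
3 | dodecylidenetriphenylphosphorane | CCCCCCCCCCCC=P(c1ccccc1)(c1ccccc1)c1ccccc1 | intermediate
4 | (Z)-pentacos-12-ene | CCCCCCCCCCC/C=C\CCCCCCCCCCCC | intermediate
5 | carbon monoxide | [C-]#[O+] | starting material
6 | benzyl alcohol | OCc1ccccc1 | starting material
7 | benzyl hexacosanoate | CCCCCCCCCCCCCCCCCCCCCCCCCC(=O)OCc1ccccc1 | target

Total step count: 2. Longest linear sequence: 2 steps.

Steps most likely to fail (the route has only two steps, so both are given, the riskier first):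

Step 2. Acyl-palladium species may be intercepted before the walk to the chain end is complete, because benzyl alcohol is bulkier and less nucleophilic than methanol, which would give branched (mainly 2-methyl) esters that are hard to remove from a waxy product. Benzyl alcohol may also be lost by acid-catalysed ether formation or benzylation of the solvent, and the water so formed would divert the acyl to the free acid. Fallback: the benzyl group is no longer introduced in the carbonylation. Setting out from 4, the isomerising carbonylation is run in its best-precedented form with methanol as solvent and nucleophile (Pd(OAc)2, the same diphosphine, MeSO3H, CO 30 bar, 90 °C) to give methyl hexacosanoate F1, which is freed from branched isomers by recrystallisation. F1 is then transesterified with 6 (Ti(OiPr)4 cat., toluene, reflux with distillative removal of methanol), and the route is rejoined at 7.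

Step 1. The basic ylide may enolise the aldehyde and cause aldol self-condensation, ylide formation may be incomplete, and the waxy hydrocarbon may be lost on removal of the phosphine oxide. Fallback: the olefin is made by addition and elimination instead of olefination. Setting out from 2, commercial dodecylmagnesium bromide is added (THF, 0 °C) to give the symmetrical secondary alcohol pentacosan-13-ol F2. Acid-catalysed dehydration (TsOH cat., xylene, reflux, Dean–Stark) should then give pentacos-12-ene as a mixture of 4 and (E)-pentacos-12-ene F3. Any positional isomers formed by hydride shift are equally acceptable to step 2, and the route is rejoined at 4.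

Further compounds
F1 | step 2 | methyl hexacosanoate | CCCCCCCCCCCCCCCCCCCCCCCCCC(=O)OC
F2 | step 1 | pentacosan-13-ol | CCCCCCCCCCCCC(O)CCCCCCCCCCCC
F3 | step 1 | (E)-pentacos-12-ene | CCCCCCCCCCC/C=C/CCCCCCCCCCCC
A1 | direct plan | dodecanedioic acid | OC(=O)CCCCCCCCCCC(=O)O
A2 | direct plan | 12-(benzyloxy)-12-oxododecanoic acid | OC(=O)CCCCCCCCCCC(=O)OCc1ccccc1
A3 | direct plan | palmitic acid | CCCCCCCCCCCCCCCC(=O)O
A4 | direct plan | dibenzyl dodecanedioate | O=C(OCc1ccccc1)CCCCCCCCCCC(=O)OCc1ccccc1
A5 | direct plan | triacontane | CCCCCCCCCCCCCCCCCCCCCCCCCCCCCC
A6 | direct plan | dibenzyl docosanedioate | O=C(OCc1ccccc1)CCCCCCCCCCCCCCCCCCCCC(=O)OCc1ccccc1
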